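The route rests on cutting both carbon substituents of ring B (the salicylic acid ring) at once: the C1–CO2H and C6–pentyl bonds. In ring B, C2 (oxygen), C1 (carboxyl) and C6 (pentyl) are contiguous, exactly the 1,2,3-pattern that a 3-alkoxybenzyne delivers when a carbon nucleophile adds remote from the oxygen and the resulting ortho-alkoxy aryl anion is trapped. One operation therefore converts an aryne into the fully substituted acid by pentyl Grignard addition and CO2 capture. The aryne precursor is a phloroglucinol-derived 2-iodoaryl triflate whose three oxygens carry benzyl, triflyl and the intact ring A aroyl (depside) ester.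

Key step: step 7

Remark on the chemistry: olivetol dimethyl ether, anhydrous phloroglucinol and pentylmagnesium bromide solution are taken as commercial. The ring A acid is made by formylation then oxidation, because lithiation–carboxylation of olivetol dimethyl ether would place the carboxyl between the two methoxy groups.

Step 1
Reactants: 1 1,3-dimethoxy-5-pentylbenzene (olivetol dimethyl ether)
Product: 3 2,4-dimethoxy-6-pentylbenzaldehyde, via iminium salt 2 (not isolated)
Conditions: POCl3, DMF, 0 °C to 60 °C; then ice-water, 0 °C to rt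
Reagents that add atoms: N,N-dimethylformamide, CN(C)C=O (formyl carbon); water, O (carbonyl oxygen)
Why: Vilsmeier–Haack formylation should occur at the ring position para to one methoxy and ortho to the other (next to the pentyl chain), and hydrolysis of iminium 2 on quench releases the aldehyde with the 2,4-dimethoxy-6-pentyl pattern.

Step 2
Reactants: 3 2,4-dimethoxy-6-pentylbenzaldehyde
Product: 4 2,4-dimethoxy-6-pentylbenzoic acid
Conditions: NaClO2, NaH2PO4, 2-methyl-2-butene (excess), t-BuOH/THF/H2O, rt
Reagents that add atoms: sodium chlorite, [Na+].[O-]Cl=O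
Why: Pinnick oxidation converts the aldehyde to the acid under buffered conditions, and the alkene scavenger removes hypochlorous acid before it can chlorinate the electron-rich ring A.

Step 3
Reactants: 4 2,4-dimethoxy-6-pentylbenzoic acid; 5 phloroglucinol (benzene-1,3,5-triol)
Product: 7 3,5-dihydroxyphenyl 2,4-dimethoxy-6-pentylbenzoate, via acid chloride 6 (not isolated)
Conditions: (COCl)2, cat. DMF, CH2Cl2, 0 °C to rt, evaporate; then 5 (5 equiv), pyridine, cat. DMAP, THF, 0 °C to rt
Reagents that add atoms: none
Why: Acid chloride formation followed by DMAP-catalysed O-acylation of a phenol should give mainly the mono-ester, because the symmetric, cheap and water-soluble triol 5 is in large excess and is washed out, and basic conditions favour O- over C-acylation (the chlorine of 6 comes from oxalyl chloride and leaves as chloride).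

Step 4
Reactants: 7 3,5-dihydroxyphenyl 2,4-dimethoxy-6-pentylbenzoate
Product: 8 3,5-dihydroxy-4-iodophenyl 2,4-dimethoxy-6-pentylbenzoate
Conditions: I2 (1.0 equiv), NaHCO3, THF/H2O, 0 °C
Reagents that add atoms: iodine, II
Why: Electrophilic iodination of a resorcinol phenoxide under aqueous bicarbonate is kinetically directed to the carbon flanked by both hydroxyls, while the methyl-ether ring A is inert to iodine without an activator and the hindered ester tolerates the weak base at 0 °C.

Step 5
Reactants: 8 3,5-dihydroxy-4-iodophenyl 2,4-dimethoxy-6-pentylbenzoate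
Product: 9 3-(benzyloxy)-5-hydroxy-4-iodophenyl 2,4-dimethoxy-6-pentylbenzoate
Conditions: BnBr (1.0 equiv), K2CO3 (1.0 equiv), DMF, 0 °C to rt; unreacted 8 recovered and recycled
Reagents that add atoms: benzyl bromide, BrCc1ccccc1
Why: Williamson etherification with limiting benzyl bromide should give the mono-ether, since the two hydroxyls are equivalent by symmetry and only the degree of alkylation has to be controlled.

Step 6
Reactants: 9 3-(benzyloxy)-5-hydroxy-4-iodophenyl 2,4-dimethoxy-6-pentylbenzoate
Product: 10 3-(benzyloxy)-2-iodo-5-[(2,4-dimethoxy-6-pentylbenzoyl)oxy]phenyl trifluoromethanesulfonate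
Conditions: Tf2O, pyridine, CH2Cl2, −20 °C to 0 °C
Reagents that add atoms: trifluoromethanesulfonic anhydride, O=S(=O)(OS(=O)(=O)C(F)(F)F)C(F)(F)F
Why: O-Sulfonylation of the single remaining phenol with triflic anhydride and pyridine is a standard triflation that leaves the ester, the benzyl ether and the C–I bond untouched.

Step 7
Reactants: 10 3-(benzyloxy)-2-iodo-5-[(2,4-dimethoxy-6-pentylbenzoyl)oxy]phenyl trifluoromethanesulfonate; 11 pentylmagnesium bromide; 12 carbon dioxide
Product: 16 2-(benzyloxy)-4-[(2,4-dimethoxy-6-pentylbenzoyl)oxy]-6-pentylbenzoic acid, via magnesiated aryl triflate 13 (not isolated), via aryne 14 (not isolated), via pentylated aryl Grignard 15 (not isolated)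
Conditions: 10 in THF added slowly to 11 (2.5 equiv), THF, −78 °C to −30 °C; then dry CO2 (12) gas, −78 °C to 0 °C; then 1 M aq. HCl, 0 °C
Reagents that add atoms: none
Why: Iodine–magnesium exchange by 11 at the iodine-bearing carbon of 10 gives 13, which expels triflate from the neighbouring carbon at low temperature to form aryne 14; a second equivalent of 11 adds across the strained triple bond to give 15, which 12 carboxylates (aryne carbomagnesiation followed by Grignard carboxylation, the known three-component coupling of 3-alkoxybenzynes). No ring is closed and no stereocenter is formed. The selectivity needed is regiochemical: pentyl must bond to the former triflate carbon (C6 of 16) and magnesium must end on the former iodine carbon (C1), and the benzyloxy group on the adjacent C2 should secure this because its C–O bond inductively stabilises the aryl anion developing beside it and distorts the aryne so that the remote carbon is the more electrophilic, while the aroyloxy group further round the ring has only a weak influence. Using 11 for both the exchange and the addition leaves no second carbon nucleophile to compete for 14, and slow addition of 10 into excess 11 keeps the aryne from meeting 15. Chemoselectivity rests on the low temperature and on the depside carbonyl being shielded by the flanking methoxy and pentyl groups of ring A, so that exchange at the activated C–I bond should outrun addition to the ester or attack at the triflate sulfur.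

Step 8
Reactants: 16 2-(benzyloxy)-4-[(2,4-dimethoxy-6-pentylbenzoyl)oxy]-6-pentylbenzoic acid
Product: 17 4-[(2,4-dimethoxy-6-pentylbenzoyl)oxy]-2-hydroxy-6-pentylbenzoic acid
Conditions: H2 (1 atm), 10% Pd/C, EtOAc, rt
Reagents that add atoms: none
Why: Catalytic hydrogenolysis cleaves only the benzyl ether, and the neutral room-temperature conditions spare the aryl ester and avoid decarboxylation of the salicylic acid.

Compound list
1 | 1,3-dimethoxy-5-pentylbenzene (olivetol dimethyl ether) | CCCCCc1cc(OC)cc(OC)c1 | starting material
2 | (2,4-dimethoxy-6-pentylbenzylidene)dimethyliminium dichlorophosphate | CCCCCc1cc(OC)cc(OC)c1C=[N+](C)C.[O-]P(=O)(Cl)Cl | intermediate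
3 | 2,4-dimethoxy-6-pentylbenzaldehyde | CCCCCc1cc(OC)cc(OC)c1C=O | intermediate
4 | 2,4-dimethoxy-6-pentylbenzoic acid | CCCCCc1cc(OC)cc(OC)c1C(=O)O | intermediate
5 | phloroglucinol (benzene-1,3,5-triol) | Oc1cc(O)cc(O)c1 | starting material
6 | 2,4-dimethoxy-6-pentylbenzoyl chloride | CCCCCc1cc(OC)cc(OC)c1C(=O)Cl | intermediate
7 | 3,5-dihydroxyphenyl 2,4-dimethoxy-6-pentylbenzoate | CCCCCc1cc(OC)cc(OC)c1C(=O)Oc1cc(O)cc(O)c1 | intermediate
8 | 3,5-dihydroxy-4-iodophenyl 2,4-dimethoxy-6-pentylbenzoate | CCCCCc1cc(OC)cc(OC)c1C(=O)Oc1cc(O)c(I)c(O)c1 | intermediate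
9 | 3-(benzyloxy)-5-hydroxy-4-iodophenyl 2,4-dimethoxy-6-pentylbenzoate | CCCCCc1cc(OC)cc(OC)c1C(=O)Oc1cc(O)c(I)c(OCc2ccccc2)c1 | intermediate
10 | 3-(benzyloxy)-2-iodo-5-[(2,4-dimethoxy-6-pentylbenzoyl)oxy]phenyl trifluoromethanesulfonate | CCCCCc1cc(OC)cc(OC)c1C(=O)Oc1cc(OCc2ccccc2)c(I)c(OS(=O)(=O)C(F)(F)F)c1 | intermediate
11 | pentylmagnesium bromide | CCCCC[Mg]Br | starting material
12 | carbon dioxide | O=C=O | starting material
13 | bromo{2-(benzyloxy)-4-[(2,4-dimethoxy-6-pentylbenzoyl)oxy]-6-[(trifluoromethanesulfonyl)oxy]phenyl}magnesium | CCCCCc1cc(OC)cc(OC)c1C(=O)Oc1cc(OCc2ccccc2)c([Mg]Br)c(OS(=O)(=O)C(F)(F)F)c1 | intermediate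
14 | 3-(benzyloxy)-5-[(2,4-dimethoxy-6-pentylbenzoyl)oxy]benzyne | CCCCCc1cc(OC)cc(OC)c1C(=O)OC1=CC#CC(OCc2ccccc2)=C1 | intermediate
15 | bromo{2-(benzyloxy)-4-[(2,4-dimethoxy-6-pentylbenzoyl)oxy]-6-pentylphenyl}magnesium | CCCCCc1cc(OC)cc(OC)c1C(=O)Oc1cc(CCCCC)c([Mg]Br)c(OCc2ccccc2)c1 | intermediate
16 | 2-(benzyloxy)-4-[(2,4-dimethoxy-6-pentylbenzoyl)oxy]-6-pentylbenzoic acid | CCCCCc1cc(OC(=O)c2c(CCCCC)cc(OC)cc2OC)cc(OCc2ccccc2)c1C(=O)O | intermediate
17 | 4-[(2,4-dimethoxy-6-pentylbenzoyl)oxy]-2-hydroxy-6-pentylbenzoic acid | CCCCCc1cc(OC(=O)c2c(CCCCC)cc(OC)cc2OC)cc(O)c1C(=O)O | target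

Total step count: 8. Longest linear sequence: 8 steps (1 to 17).

Steps most likely to fail

Step 7. The Grignard reagent may add to the depside ester or attack the triflate sulfur in competition with exchange, regioselectivity of the aryne addition may erode, or 15 may be protonated before carboxylation. Hexanoic acid from surplus 11 and CO2 would also have to be removed on chromatography. The fallback sets out from 10 and comes back at 17, making the same two bonds by two palladium-catalysed couplings that use the reactivity gap between C–I and C–OTf and avoid any strongly basic organometallic. Benzyloxycarbonylation of the C–I bond of 10 (Pd(OAc)2, Xantphos, CO 1 atm, BnOH, Et3N, toluene, 70 °C) should give benzyl 2-(benzyloxy)-4-[(2,4-dimethoxy-6-pentylbenzoyl)oxy]-6-[(trifluoromethanesulfonyl)oxy]benzoate F1. Negishi coupling of its triflate, now activated by the ortho ester, with commercial pentylzinc bromide (PdCl2(dppf), THF, 50 °C) should give benzyl 2-(benzyloxy)-4-[(2,4-dimethoxy-6-pentylbenzoyl)oxy]-6-pentylbenzoate F2. Hydrogenolysis (H2, Pd/C, EtOAc, rt) then removes both benzyl groups and arrives at 17.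

Step 5. Over-alkylation is the risk: the phenoxide of the mono-ether is about as nucleophilic as that of the diol, so conversion to 9 is capped near the statistical limit. The fallback sets out from 8 and comes back at 10 by reversing the order of the two O-functionalisations. Mono-triflation of 8 (Tf2O 1.0 equiv, pyridine, CH2Cl2, −78 °C) should stop more cleanly at one sulfonate, because the first triflyl group withdraws electron density from the remaining hydroxyl, and would give 3-hydroxy-2-iodo-5-[(2,4-dimethoxy-6-pentylbenzoyl)oxy]phenyl trifluoromethanesulfonate F3. Mitsunobu etherification of this more acidic phenol with benzyl alcohol (PPh3, DIAD, THF, 0 °C to rt) then gives 10 under neutral conditions that leave triflate and ester alone.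

Step 3. Over-acylation to di- and tri-esters, or sluggish acylation by the hindered acid chloride, would waste the ring A acid. The fallback sets out from acid chloride 6 and comes back at 7, removing the statistics by using a phloroglucinol with two oxygens already masked. Commercial 3,5-bis(benzyloxy)phenol (SMILES Oc1cc(OCc2ccccc2)cc(OCc2ccccc2)c1) is acylated with 6 (pyridine, DMAP, CH2Cl2, rt) to give 3,5-bis(benzyloxy)phenyl 2,4-dimethoxy-6-pentylbenzoate F4. Hydrogenolysis (H2, Pd/C, EtOAc, rt) then frees both hydroxyls to give 7.

Further compounds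
F1 | step 7 | benzyl 2-(benzyloxy)-4-[(2,4-dimethoxy-6-pentylbenzoyl)oxy]-6-[(trifluoromethanesulfonyl)oxy]benzoate | O=C(OCc1ccccc1)c1c(OCc2ccccc2)cc(OC(=O)c2c(CCCCC)cc(OC)cc2OC)cc1OS(=O)(=O)C(F)(F)F
F2 | step 7 | benzyl 2-(benzyloxy)-4-[(2,4-dimethoxy-6-pentylbenzoyl)oxy]-6-pentylbenzoate | O=C(OCc1ccccc1)c1c(OCc2ccccc2)cc(OC(=O)c2c(CCCCC)cc(OC)cc2OC)cc1CCCCC
F3 | step 5 | 3-hydroxy-2-iodo-5-[(2,4-dimethoxy-6-pentylbenzoyl)oxy]phenyl trifluoromethanesulfonate | CCCCCc1cc(OC)cc(OC)c1C(=O)Oc1cc(O)c(I)c(OS(=O)(=O)C(F)(F)F)c1
F4 | step 3 | 3,5-bis(benzyloxy)phenyl 2,4-dimethoxy-6-pentylbenzoate | CCCCCc1cc(OC)cc(OC)c1C(=O)Oc1cc(OCc2ccccc2)cc(OCc2ccccc2)c1
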